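**Retrosynthetic overview**
- The target is an all-trans 1,2,3-trisubstituted indane (C-1 carries the CH(OH)Ar side chain, C-2 the resorcinol ring, C-3 the 4-hydroxyphenyl ring) with an exocyclic (S)-carbinol carbon Cα. All six phenols travel as benzyl ethers and are freed last.
- Enabling feature: with Cα at the ketone level and a carboxyl standing in for the resorcinol ring on C-2, C-1 and C-2 are the two α-carbons of a 1,4-dicarbonyl unit, held on adjacent positions of the benzo ring. The cyclopentane is therefore closed across C-1–C-2 by oxidative coupling of a ketone/ester bis-enolate.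
- Before the key step: formylation, olefination, rhodium-catalysed asymmetric arylation (sets C-3) and palladium-catalysed ketone α-arylation give the open keto ester.
- After the key step: C-3 relays trans to C-2 and C-1; the ester is cleaved, the ketone is reduced under catalyst control (Cα), and the carboxyl is exchanged for the resorcinol ring by decarboxylative arylation anti to both neighbours.
- Ring order: the benzo ring is bought; the only ring formed is the five-membered ring (step 5).

Key step: step 5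

Remark on the chemistry: indane locants of the target are used throughout; the sense of induction of the two chiral catalysts (steps 3 and 7) is assigned from their established empirical models.

**Step 1**
Reactants: 1 1,3-bis(benzyloxy)-5-bromobenzene
Product: 3 2,4-bis(benzyloxy)-6-bromobenzaldehyde, via aryl iminium chloride 2 (not isolated)
Conditions: POCl3, DMF, 0 → 80 °C; then H2O
Reagents that add atoms: N,N-dimethylformamide CN(C)C=O; water O
Why: Vilsmeier–Haack formylation; the position ortho to bromine is para to one ether and ortho to the other and is less hindered than the position between the two ethers, so the formyl group should enter there.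

**Step 2**
Reactants: 3 2,4-bis(benzyloxy)-6-bromobenzaldehyde; 4 tert-butyl (diethoxyphosphoryl)acetate
Product: 5 tert-butyl (2E)-3-[2,4-bis(benzyloxy)-6-bromophenyl]prop-2-enoate
Conditions: NaH, THF, 0 °C → rt
Reagents that add atoms: none
Why: Horner–Wadsworth–Emmons olefination with a stabilised phosphonate anion should give the (E)-enoate; the tert-butyl ester is chosen because it resists Claisen acylation later.

**Step 3**
Reactants: 5 tert-butyl (2E)-3-[2,4-bis(benzyloxy)-6-bromophenyl]prop-2-enoate; 6 [4-(benzyloxy)phenyl]boronic acid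
Product: 7 tert-butyl (3R)-3-[4-(benzyloxy)phenyl]-3-[2,4-bis(benzyloxy)-6-bromophenyl]propanoate
Conditions: Rh(acac)(C2H4)2 (3 mol%), (S)-BINAP (3.3 mol%), 6 (3 equiv), dioxane/H2O 10:1, 100 °C
Reagents that add atoms: none
Why: Hayashi–Miyaura asymmetric 1,4-addition; the aryl–rhodium species inserts the enoate and, by the face-selection model for (E)-enoates, the (S)-BINAP complex should give the 3R centre (later indane C-3), leaving the aryl bromide untouched.

**Step 4**
Reactants: 7 tert-butyl (3R)-3-[4-(benzyloxy)phenyl]-3-[2,4-bis(benzyloxy)-6-bromophenyl]propanoate; 8 1-[4-(benzyloxy)phenyl]ethan-1-one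
Product: 9 tert-butyl (3R)-3-[4-(benzyloxy)phenyl]-3-[2,4-bis(benzyloxy)-6-{2-[4-(benzyloxy)phenyl]-2-oxoethyl}phenyl]propanoate
Conditions: Pd2(dba)3 (2 mol%), XPhos (5 mol%), K3PO4, toluene, 90 °C
Reagents that add atoms: none
Why: Palladium-catalysed ketone α-arylation (Buchwald–Hartwig type); the methyl ketone enolate should couple once with the hindered aryl bromide, and the weak base leaves the tert-butyl ester and the non-acidic C-3 stereocentre intact.

**Step 5**
Reactants: 9 tert-butyl (3R)-3-[4-(benzyloxy)phenyl]-3-[2,4-bis(benzyloxy)-6-{2-[4-(benzyloxy)phenyl]-2-oxoethyl}phenyl]propanoate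
Product: 11 tert-butyl (1R,2S,3R)-1-[4-(benzyloxy)benzoyl]-4,6-bis(benzyloxy)-3-[4-(benzyloxy)phenyl]-2,3-dihydro-1H-indene-2-carboxylate, via dilithium bis-enolate 10 (not isolated)
Conditions: LiN(i-Pr)2 (2.2 equiv), THF, −78 °C; then Fe(acac)3 (2.2 equiv), −78 °C → rt, high dilution; then DBU (cat.), CH2Cl2, rt
Reagents that add atoms: none
Why: Two equivalents of LiN(i-Pr)2 give the ketone/ester bis-enolate 10; single-electron oxidation of the more electron-rich ester enolate by Fe(acac)3 gives an α-ester radical that adds to the α-carbon of the neighbouring ketone enolate, and the resulting ketyl radical anion is oxidised by the second equivalent of the trivalent iron salt to the 1,4-dicarbonyl compound (oxidative enolate heterocoupling). The closest known reaction type is the iron- or copper-mediated oxidative cross-coupling of ketone enolates with ester or amide enolates, which is also known in ring-forming form. The cyclopentane closes by a 5-exo-trig radical addition in which both enolate double bonds lie outside the forming ring. C-2 is set by bond formation on the enolate face anti to the C-3 aryl group (allylic 1,3-strain keeps the C-3 hydrogen in the enolate plane), which places the ester trans to that aryl group; C-1 is set trans to the C-2 ester and, being α to the aryl ketone, is corrected to this thermodynamic configuration by the DBU treatment. The step needs ring closure to win over dimerisation and carbon–oxygen coupling: the two enolate carbons are held 1,5 on adjacent positions of the benzo ring, the reaction is run dilute, and the tert-butyl ester prevents Claisen acylation of the ketone enolate.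

**Step 6**
Reactants: 11 tert-butyl (1R,2S,3R)-1-[4-(benzyloxy)benzoyl]-4,6-bis(benzyloxy)-3-[4-(benzyloxy)phenyl]-2,3-dihydro-1H-indene-2-carboxylate
Product: 12 (1R,2S,3R)-1-[4-(benzyloxy)benzoyl]-4,6-bis(benzyloxy)-3-[4-(benzyloxy)phenyl]-2,3-dihydro-1H-indene-2-carboxylic acid
Conditions: CF3CO2H/CH2Cl2 1:4, 0 °C → rt
Reagents that add atoms: none
Why: Acidolysis of the tert-butyl ester (loss of 2-methylpropene) is done at the ketone stage, before the acid-labile benzylic carbinol exists; benzyl aryl ethers and the trans-configured ketone should survive.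

**Step 7**
Reactants: 12 (1R,2S,3R)-1-[4-(benzyloxy)benzoyl]-4,6-bis(benzyloxy)-3-[4-(benzyloxy)phenyl]-2,3-dihydro-1H-indene-2-carboxylic acid
Product: 13 (1R,2S,3R)-4,6-bis(benzyloxy)-1-{(S)-[4-(benzyloxy)phenyl](hydroxy)methyl}-3-[4-(benzyloxy)phenyl]-2,3-dihydro-1H-indene-2-carboxylic acid
Conditions: RuCl[(S,S)-TsDPEN](p-cymene) (3 mol%), HCO2H/Et3N 5:2, DMF, 40 °C
Reagents that add atoms: none
Why: Noyori asymmetric transfer hydrogenation of the aryl ketone; the (S,S) catalyst recognises the aryl group and should give the (S)-carbinol under catalyst control, the trans carboxyl group cannot lactonise, and reduction at this stage removes the β-acyl group that could migrate in the radical step that follows.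

**Step 8**
Reactants: 13 (1R,2S,3R)-4,6-bis(benzyloxy)-1-{(S)-[4-(benzyloxy)phenyl](hydroxy)methyl}-3-[4-(benzyloxy)phenyl]-2,3-dihydro-1H-indene-2-carboxylic acid; 1 1,3-bis(benzyloxy)-5-bromobenzene
Product: 14 (S)-[4-(benzyloxy)phenyl]{(1R,2S,3R)-4,6-bis(benzyloxy)-2-[3,5-bis(benzyloxy)phenyl]-3-[4-(benzyloxy)phenyl]-2,3-dihydro-1H-inden-1-yl}methanol
Conditions: Ir[dF(CF3)ppy]2(dtbbpy)PF6 (2 mol%), NiCl2·glyme (10 mol%), dtbbpy (15 mol%), Cs2CO3 (1.5 equiv), DMF, blue LEDs, rt
Reagents that add atoms: none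
Why: Metallaphotoredox decarboxylative arylation; oxidation of the caesium carboxylate and loss of CO2 give the planar secondary C-2 radical, which the aryl–nickel species formed from 1 should capture on the face anti to both flanking substituents, so the resorcinol ring ends trans to the C-1 side chain and the C-3 aryl group.

**Step 9**
Reactants: 14 (S)-[4-(benzyloxy)phenyl]{(1R,2S,3R)-4,6-bis(benzyloxy)-2-[3,5-bis(benzyloxy)phenyl]-3-[4-(benzyloxy)phenyl]-2,3-dihydro-1H-inden-1-yl}methanol
Product: 15 (1R,2S,3R)-2-(3,5-dihydroxyphenyl)-1-[(S)-hydroxy(4-hydroxyphenyl)methyl]-3-(4-hydroxyphenyl)-2,3-dihydro-1H-indene-4,6-diol (CNP0214825.2)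
Conditions: H2 (1 atm), Pd/C, EtOAc/MeOH, rt; stopped at complete debenzylation
Reagents that add atoms: none
Why: Catalytic hydrogenolysis of the six benzyl aryl ethers; under neutral conditions the secondary benzylic alcohol is cleaved much more slowly, and no stereocentre is touched.

**Compound list**
1 | 1,3-bis(benzyloxy)-5-bromobenzene | Brc1cc(OCc2ccccc2)cc(OCc2ccccc2)c1 | starting material
2 | N-{[2,4-bis(benzyloxy)-6-bromophenyl]methylidene}-N-methylmethanaminium chloride | C[N+](C)=Cc1c(Br)cc(OCc2ccccc2)cc1OCc1ccccc1.[Cl-] | intermediate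
3 | 2,4-bis(benzyloxy)-6-bromobenzaldehyde | O=Cc1c(Br)cc(OCc2ccccc2)cc1OCc1ccccc1 | intermediate
4 | tert-butyl (diethoxyphosphoryl)acetate | CCOP(=O)(OCC)CC(=O)OC(C)(C)C | starting material
5 | tert-butyl (2E)-3-[2,4-bis(benzyloxy)-6-bromophenyl]prop-2-enoate | CC(C)(C)OC(=O)/C=C/c1c(Br)cc(OCc2ccccc2)cc1OCc1ccccc1 | intermediate
6 | [4-(benzyloxy)phenyl]boronic acid | OB(O)c1ccc(OCc2ccccc2)cc1 | starting material
7 | tert-butyl (3R)-3-[4-(benzyloxy)phenyl]-3-[2,4-bis(benzyloxy)-6-bromophenyl]propanoate | C(Oc1ccc([C@@H](CC(=O)OC(C)(C)C)c2c(Br)cc(OCc3ccccc3)cc2OCc2ccccc2)cc1)c1ccccc1 | intermediate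
8 | 1-[4-(benzyloxy)phenyl]ethan-1-one | CC(=O)c1ccc(OCc2ccccc2)cc1 | starting material
9 | tert-butyl (3R)-3-[4-(benzyloxy)phenyl]-3-[2,4-bis(benzyloxy)-6-{2-[4-(benzyloxy)phenyl]-2-oxoethyl}phenyl]propanoate | C(Oc1ccc([C@@H](CC(=O)OC(C)(C)C)c2c(CC(=O)c3ccc(OCc4ccccc4)cc3)cc(OCc3ccccc3)cc2OCc2ccccc2)cc1)c1ccccc1 | intermediate
10 | dilithium bis-enolate of 9 (ketone enolate and ester enolate, R at the diarylmethine carbon) | [Li+].[Li+].[O-]C(=Cc1cc(OCc2ccccc2)cc(OCc2ccccc2)c1[C@H](C=C([O-])OC(C)(C)C)c1ccc(OCc2ccccc2)cc1)c1ccc(OCc2ccccc2)cc1 | intermediate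
11 | tert-butyl (1R,2S,3R)-1-[4-(benzyloxy)benzoyl]-4,6-bis(benzyloxy)-3-[4-(benzyloxy)phenyl]-2,3-dihydro-1H-indene-2-carboxylate (1,2-trans, 2,3-trans) | C(Oc1ccc([C@@H]2c3c(OCc4ccccc4)cc(OCc4ccccc4)cc3[C@H](C(=O)c3ccc(OCc4ccccc4)cc3)[C@H]2C(=O)OC(C)(C)C)cc1)c1ccccc1 | intermediate
12 | (1R,2S,3R)-1-[4-(benzyloxy)benzoyl]-4,6-bis(benzyloxy)-3-[4-(benzyloxy)phenyl]-2,3-dihydro-1H-indene-2-carboxylic acid | C(Oc1ccc([C@@H]2c3c(OCc4ccccc4)cc(OCc4ccccc4)cc3[C@H](C(=O)c3ccc(OCc4ccccc4)cc3)[C@H]2C(=O)O)cc1)c1ccccc1 | intermediate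
13 | (1R,2S,3R)-4,6-bis(benzyloxy)-1-{(S)-[4-(benzyloxy)phenyl](hydroxy)methyl}-3-[4-(benzyloxy)phenyl]-2,3-dihydro-1H-indene-2-carboxylic acid | C(Oc1ccc([C@@H]2c3c(OCc4ccccc4)cc(OCc4ccccc4)cc3[C@H]([C@H](O)c3ccc(OCc4ccccc4)cc3)[C@H]2C(=O)O)cc1)c1ccccc1 | intermediate
14 | (S)-[4-(benzyloxy)phenyl]{(1R,2S,3R)-4,6-bis(benzyloxy)-2-[3,5-bis(benzyloxy)phenyl]-3-[4-(benzyloxy)phenyl]-2,3-dihydro-1H-inden-1-yl}methanol | C(Oc1ccc([C@@H]2c3c(OCc4ccccc4)cc(OCc4ccccc4)cc3[C@H]([C@H](O)c3ccc(OCc4ccccc4)cc3)[C@H]2c2cc(OCc3ccccc3)cc(OCc3ccccc3)c2)cc1)c1ccccc1 | intermediate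
15 | (1R,2S,3R)-2-(3,5-dihydroxyphenyl)-1-[(S)-hydroxy(4-hydroxyphenyl)methyl]-3-(4-hydroxyphenyl)-2,3-dihydro-1H-indene-4,6-diol | Oc1ccc([C@@H]2c3c(O)cc(O)cc3[C@H]([C@H](O)c3ccc(O)cc3)[C@H]2c2cc(O)cc(O)c2)cc1 | target

**Step count and risks**
Total steps: 9. Longest linear sequence: 9 steps (1 → 15); compounds 4, 6 and 8 are bought and 1 is used twice.

Steps most likely to fail:

Step 5 (oxidative ring closure). The bis-enolate may dimerise between molecules, couple through oxygen or be over-oxidised instead of closing the hindered C-1–C-2 bond. The fallback makes the same bond by enolate alkylation and sets out from 7. Mizoroki–Heck coupling of 7 with 1-(benzyloxy)-4-ethenylbenzene (Pd(OAc)2, P(o-tol)3, K2CO3, DMF, 100 °C) should give the (E)-stilbene ester F1. Epoxidation with dimethyldioxirane (acetone, 0 °C) gives the trans-epoxide ester F2 as both diastereomers. KHMDS (THF, −78 → 0 °C) then forms the ester enolate, which opens the epoxide at the proximal carbon in a 5-exo-tet closure to the hydroxy ester F3 (mixture at C-1 and Cα). Dess–Martin oxidation followed by DBU converges all isomers, because C-1 becomes epimerisable, and the route is rejoined at 11.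

Step 8 (decarboxylative arylation). Capture of the doubly flanked secondary radical by nickel may be slow, so that hydrogen-atom quenching or β-hydride elimination takes over. The fallback changes the coupling manifold and sets out from 13. Esterification with N-hydroxyphthalimide (N,N'-diisopropylcarbodiimide, cat. DMAP, CH2Cl2) gives the redox-active ester F4, which cannot lactonise because the acyl group is trans to the side chain. Thermal nickel-catalysed decarboxylative coupling with [3,5-bis(benzyloxy)phenyl]boronic acid (NiCl2·6H2O, 4,7-diphenyl-1,10-phenanthroline, Et3N, dioxane/DMF, 75 °C) then rejoins the route at 14.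

Step 3 (asymmetric arylation). Insertion of the twisted, doubly ortho-substituted enoate into the aryl–rhodium bond may be too slow, so that protodeboronation of 6 consumes the reagent. The fallback uses a planar cyclic acceptor and sets out from 3. Chelation-controlled cleavage of the benzyl ether ortho to the aldehyde (MgBr2·OEt2, toluene/Et2O, reflux) gives the salicylaldehyde F5. Wittig olefination and lactonisation with ethyl (triphenylphosphoranylidene)acetate (N,N-diethylaniline, reflux) gives the coumarin F6. Hayashi–Miyaura addition of 6 with Rh(acac)(C2H4)2 and (R)-SEGPHOS (dioxane/H2O, 60 °C) should give the (4R)-dihydrocoumarin F7. Ring opening with KOt-Bu (t-BuOH/THF) and alkylation of the phenoxide in the same flask with benzyl bromide rejoin the route at 7.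

**Further compounds**
F1 | step 5 | tert-butyl (3R)-3-[4-(benzyloxy)phenyl]-3-{2,4-bis(benzyloxy)-6-[(E)-2-[4-(benzyloxy)phenyl]ethenyl]phenyl}propanoate | C(Oc1ccc([C@@H](CC(=O)OC(C)(C)C)c2c(/C=C/c3ccc(OCc4ccccc4)cc3)cc(OCc3ccccc3)cc2OCc2ccccc2)cc1)c1ccccc1
F2 | step 5 | tert-butyl (3R)-3-[4-(benzyloxy)phenyl]-3-{2,4-bis(benzyloxy)-6-[trans-3-[4-(benzyloxy)phenyl]oxiran-2-yl]phenyl}propanoate (both trans-epoxide diastereomers) | C(Oc1ccc([C@@H](CC(=O)OC(C)(C)C)c2c(C3OC3c3ccc(OCc4ccccc4)cc3)cc(OCc3ccccc3)cc2OCc2ccccc2)cc1)c1ccccc1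
F3 | step 5 | tert-butyl (2S,3R)-4,6-bis(benzyloxy)-1-{[4-(benzyloxy)phenyl](hydroxy)methyl}-3-[4-(benzyloxy)phenyl]-2,3-dihydro-1H-indene-2-carboxylate (mixture at C-1 and the carbinol carbon) | C(Oc1ccc([C@@H]2c3c(OCc4ccccc4)cc(OCc4ccccc4)cc3C(C(O)c3ccc(OCc4ccccc4)cc3)[C@H]2C(=O)OC(C)(C)C)cc1)c1ccccc1
F4 | step 8 | 1,3-dioxoisoindolin-2-yl (1R,2S,3R)-4,6-bis(benzyloxy)-1-{(S)-[4-(benzyloxy)phenyl](hydroxy)methyl}-3-[4-(benzyloxy)phenyl]-2,3-dihydro-1H-indene-2-carboxylate | C(Oc1ccc([C@@H]2c3c(OCc4ccccc4)cc(OCc4ccccc4)cc3[C@H]([C@H](O)c3ccc(OCc4ccccc4)cc3)[C@H]2C(=O)ON2C(=O)c3ccccc3C2=O)cc1)c1ccccc1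
F5 | step 3 | 4-(benzyloxy)-2-bromo-6-hydroxybenzaldehyde | O=Cc1c(O)cc(OCc2ccccc2)cc1Br
F6 | step 3 | 7-(benzyloxy)-5-bromo-2H-chromen-2-one | O=c1ccc2c(Br)cc(OCc3ccccc3)cc2o1
F7 | step 3 | (4R)-7-(benzyloxy)-4-[4-(benzyloxy)phenyl]-5-bromo-3,4-dihydro-2H-chromen-2-one | O=C1C[C@H](c2ccc(OCc3ccccc3)cc2)c2c(Br)cc(OCc3ccccc3)cc2O1
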